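**Retrosynthetic overview**

1. Target 27 (quinone numbering: C1=O, C2–OMe, C3–indol-3-yl, C4=O, C5–OMe, C6–(7-prenylindol-3-yl)) ⇐ O-methylation of the C5–OH hydroxyquinone 26 ⇐ N-detosylation of 25 ⇐ fluoride desilylation and autoxidation of the hexasubstituted phenol 23.
2. Key disconnection: ring bonds C1–C2 and C5–C6, made together in a Danheiser benzannulation between a four-carbon unit C2–C3–C4–C5 (cyclobutenone 7) and a two-carbon unit C6–C1 (siloxyalkyne 18).
3. Enabling feature: the four ring carbons without an indole (C1, C2, C4, C5) all carry oxygen. C2(OMe)–C3(indolyl)–C4(O)–C5(O) is therefore a squaric-acid four-membered ring with one oxygen exchanged for indol-3-yl, and C6(aryl)–C1(O) is an aryl ynol ether whose polarity (nucleophilic C6, oxygenated C1) matches the vinylketene released from that ring.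
4. 7 ⇐ dimethyl squarate 1 by mono-reduction, O-silylation and indol-3-yllithium addition with 1,3-carbonyl transposition; 18 ⇐ 7-bromoindole 8 by linear-selective prenyl cross-coupling, C3-iodination/N-tosylation, Sonogashira alkynylation and acetylide oxidation/O-silylation.
5. Ring order: both indole rings and the four-membered ring are bought; the only ring built is the six-membered carbocycle (step 9, through a transient second cyclobutenone).

Key step: step 9

Remark: the target is achiral; every sp3 ring centre that appears on the way (in 2, 3, 6, 7, 20, 22) is racemic and is erased later, so no stereocentre has to be set.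

**Route**

Step 1
Reactants: 1 dimethyl squarate (3,4-dimethoxycyclobut-3-ene-1,2-dione)
Product: 2 4-hydroxy-2,3-dimethoxycyclobut-2-en-1-one (racemic)
Conditions: LiAlH(OtBu)3 (1.05 equiv), THF, −78 → −20 °C; aq. Rochelle salt
Reagents that add atoms: none
Why: Chemoselective 1,2-hydride reduction of one of the two equivalent carbonyls by a bulky single-hydride donor, a known mono-reduction of dialkyl squarates in which the alkoxide formed deactivates the second carbonyl; the new centre is racemic and vanishes in step 9.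

Step 2
Reactants: 2 4-hydroxy-2,3-dimethoxycyclobut-2-en-1-one
Product: 3 4-[(tert-butyldimethylsilyl)oxy]-2,3-dimethoxycyclobut-2-en-1-one (racemic)
Conditions: TBSCl, imidazole, DMF, 0 °C → rt
Reagents that add atoms: tert-butyldimethylsilyl chloride, CC(C)(C)[Si](C)(C)Cl
Why: O-Silylation of a secondary alcohol under mild basic conditions, which avoids the acid-induced loss of methanol that would lead to the semisquarate.

Step 3
Reactants: 3 4-[(tert-butyldimethylsilyl)oxy]-2,3-dimethoxycyclobut-2-en-1-one; 4 3-bromo-1-(triisopropylsilyl)-1H-indole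
Product: 7 4-[(tert-butyldimethylsilyl)oxy]-2-methoxy-3-[1-(triisopropylsilyl)-1H-indol-3-yl]cyclobut-2-en-1-one (racemic), via 3-lithioindole 5 (not isolated), via lithium alkoxide adduct 6 (not isolated)
Conditions: 4, t-BuLi (2.0 equiv), THF, −78 °C; then 3, −78 °C; then (CF3CO)2O, −78 → 0 °C; aq. NaHCO3
Reagents that add atoms: water, O
Why: Bromine–lithium exchange gives a 3-lithioindole that the bulky N-silyl group keeps from migrating to C2, and its 1,2-addition to the cyclobutenone carbonyl followed by trifluoroacetylation-induced ionisation and hydrolysis of the methoxy-stabilised allyl cation at its methoxy terminus is the established squarate addition/1,3-carbonyl transposition sequence, which places the indole on C3 and the carbonyl next to the remaining OMe.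

Step 4
Reactants: 8 7-bromo-1H-indole; 9 4,4,5,5-tetramethyl-2-(3-methylbut-2-en-1-yl)-1,3,2-dioxaborolane (prenylboronic acid pinacol ester)
Product: 10 7-(3-methylbut-2-en-1-yl)-1H-indole
Conditions: PdCl2(IPent)(3-chloropyridine) (2 mol %; IPent = 1,3-bis[2,6-di(pentan-3-yl)phenyl]imidazol-2-ylidene), aq. KOH, THF, 65 °C
Reagents that add atoms: none
Why: Suzuki–Miyaura coupling of an allylic boronate, in which a very bulky N-heterocyclic carbene ligand is known to direct reductive elimination to the unsubstituted allyl terminus so that the linear prenyl arene and not the reverse-prenyl isomer should form; free NH bromoindoles are competent partners.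

Step 5
Reactants: 10 7-(3-methylbut-2-en-1-yl)-1H-indole
Product: 12 3-iodo-7-(3-methylbut-2-en-1-yl)-1-(4-methylbenzenesulfonyl)-1H-indole, via 3-iodoindole 11 (not isolated)
Conditions: KOH, I2 (1.02 equiv), DMF, 0 °C → rt; then TsCl, rt
Reagents that add atoms: iodine, II; 4-methylbenzenesulfonyl chloride, Cc1ccc(cc1)S(Cl)(=O)=O
Why: Electrophilic aromatic iodination of the indolide at C3 (far faster than any reaction of iodine with the trisubstituted alkene under basic conditions) followed in the same flask by N-sulfonylation of the light-sensitive 3-iodoindole, the sulfonyl group tempering the indole for the alkyne chemistry that follows.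

Step 6
Reactants: 12 3-iodo-7-(3-methylbut-2-en-1-yl)-1-(4-methylbenzenesulfonyl)-1H-indole; 13 ethynyltrimethylsilane
Product: 14 7-(3-methylbut-2-en-1-yl)-1-(4-methylbenzenesulfonyl)-3-[(trimethylsilyl)ethynyl]-1H-indole
Conditions: PdCl2(PPh3)2 (3 mol %), CuI (5 mol %), Et3N, THF, rt
Reagents that add atoms: none
Why: Sonogashira coupling at the reactive C3–I bond, which proceeds at room temperature and leaves the prenyl alkene untouched.

Step 7
Reactants: 14 7-(3-methylbut-2-en-1-yl)-1-(4-methylbenzenesulfonyl)-3-[(trimethylsilyl)ethynyl]-1H-indole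
Product: 15 3-ethynyl-7-(3-methylbut-2-en-1-yl)-1-(4-methylbenzenesulfonyl)-1H-indole
Conditions: K2CO3 (0.2 equiv), MeOH/THF, 0 °C, 30 min
Reagents that add atoms: none
Why: Base-catalysed methanolysis of the C(sp)–Si bond (protodesilylation), which at 0 °C with catalytic carbonate is much faster than methanolysis of the N-sulfonyl group.

Step 8
Reactants: 15 3-ethynyl-7-(3-methylbut-2-en-1-yl)-1-(4-methylbenzenesulfonyl)-1H-indole
Product: 18 7-(3-methylbut-2-en-1-yl)-1-(4-methylbenzenesulfonyl)-3-{[(triisopropylsilyl)oxy]ethynyl}-1H-indole, via lithium acetylide 16 (not isolated), via lithium ynolate 17 (not isolated)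
Conditions: LiN(SiMe3)2 (2.2 equiv), t-BuOOH (1.1 equiv), THF, −78 → 0 °C; then TIPSOTf (1.2 equiv), −78 °C; pentane, aq. NaHCO3; used promptly
Reagents that add atoms: tert-butyl hydroperoxide, CC(C)(C)OO; triisopropylsilyl trifluoromethanesulfonate, CC(C)[Si](OS(=O)(=O)C(F)(F)F)(C(C)C)C(C)C
Why: Oxidation of a lithium acetylide by lithium tert-butyl peroxide (electrophilic oxygen transfer to carbon) gives the ynolate, and the bulky silyl triflate silylates it on oxygen rather than carbon, the standard entry to aryl siloxyalkynes.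

Step 9
Reactants: 7 4-[(tert-butyldimethylsilyl)oxy]-2-methoxy-3-[1-(triisopropylsilyl)-1H-indol-3-yl]cyclobut-2-en-1-one; 18 7-(3-methylbut-2-en-1-yl)-1-(4-methylbenzenesulfonyl)-3-{[(triisopropylsilyl)oxy]ethynyl}-1H-indole
Product: 23 2-[(tert-butyldimethylsilyl)oxy]-4-methoxy-6-[7-(3-methylbut-2-en-1-yl)-1-(4-methylbenzenesulfonyl)-1H-indol-3-yl]-5-[(triisopropylsilyl)oxy]-3-[1-(triisopropylsilyl)-1H-indol-3-yl]phenol, via vinylketene 19 (not isolated), via vinylcyclobutenone 20 (not isolated), via dienylketene 21 (not isolated), via cyclohexadienone 22 (not isolated)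
Conditions: 18 (1.3 equiv), toluene (0.2 M), 80 → 110 °C, argon
Reagents that add atoms: none
Why: On heating, 7 should open by a 4π electrocyclic reaction (siloxy donor rotating outward) to vinylketene 19, whose ketene C=C adds across the siloxyalkyne in a regioselective [2+2] cycloaddition that makes both new ring bonds in one event, the ketene carbonyl carbon (future C5) bonding to the nucleophilic indolyl-bearing alkyne carbon (future C6) and the methoxy-bearing ketene carbon (future C2) bonding to the siloxy-bearing carbon (future C1) to give 20; a second 4π opening (OMe outward, vinyl inward) leads to the (Z)-dienylketene 21, which closes to 22 and tautomerises to the phenol. The closest known reaction type is the Danheiser benzannulation of cyclobutenones with trialkylsiloxyalkynes, which gives exactly this pattern, with the alkyne substituent flanked by the new OH and the OSi group. The six-membered ring is closed by a thermally allowed disrotatory 6π electrocyclisation of 21, re-forming the C4–C5 bond that the first ring opening had broken, and the transient four-membered ring of 20 is closed by the [2+2] step. No stereocentre remains in 23, since the sp3 centres of 20 and 22 are racemic and vanish on ring opening and enolisation. The selectivity needed is the head-to-tail orientation of the [2+2] step, secured by matched polarisation (electrophilic central ketene carbon against the beta carbon of the ynol silyl ether, the only carbon activated by the oxygen lone pair), together with outward rotation of the oxygen donors in both ring openings. Both indole nitrogens are blocked and no free OH exists before the last tautomerisation, so the ketenes 19 and 21 meet no heteroatom nucleophile that could divert them.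

Step 10
Reactants: 23 the hexasubstituted phenol
Product: 25 5-hydroxy-3-(1H-indol-3-yl)-2-methoxy-6-[7-(3-methylbut-2-en-1-yl)-1-(4-methylbenzenesulfonyl)-1H-indol-3-yl]cyclohexa-2,5-diene-1,4-dione (target numbering), via triol 24 (not isolated)
Conditions: Bu4NF (4 equiv), THF, 0 °C → rt, argon; then air (O2), rt; AcOH quench
Reagents that add atoms: none
Why: Fluoride-mediated desilylation should cleave both aryl silyl ethers and the N–Si bond while the N-sulfonyl group stays, and autoxidation of the electron-rich benzene-1,2,4-triol can only give the 2-hydroxy-1,4-benzoquinone with carbonyls at the para pair C1/C4 and OH left on C5, so that any O-to-O silyl shift between the neighbouring oxygens of 23 would be without consequence.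

Step 11
Reactants: 25 the N-tosyl hydroxyquinone
Product: 26 5-hydroxy-3-(1H-indol-3-yl)-2-methoxy-6-[7-(3-methylbut-2-en-1-yl)-1H-indol-3-yl]cyclohexa-2,5-diene-1,4-dione
Conditions: Cs2CO3 (3 equiv), MeOH/THF (1:2), 40 °C; aq. citric acid
Reagents that add atoms: none
Why: Base-mediated methanolysis of an N-sulfonylindole (methoxide attacks sulfur, the quinone-conjugated indolide leaves), during which the hydroxyquinone is held as its inert caesium salt and the remaining methoxy group can only undergo degenerate exchange.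

Step 12
Reactants: 26 the hydroxyquinone
Product: 27 3-(1H-indol-3-yl)-2,5-dimethoxy-6-[7-(3-methylbut-2-en-1-yl)-1H-indol-3-yl]cyclohexa-2,5-diene-1,4-dione (target, CNP0256613.0)
Conditions: Me3SiCHN2 (1.5 equiv), MeOH/toluene (1:4), 0 °C → rt
Reagents that add atoms: (trimethylsilyl)diazomethane, C[Si](C)(C)C=[N+]=[N-]
Why: O-Methylation of a vinylogous carboxylic acid by a diazoalkane (protonation, then collapse of the ion pair), selective for the acidic quinone hydroxyl over the two indole NH groups and expected to give the para-quinone ether, the more stable of the two O-alkylation modes.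

**Compound list**

1 | dimethyl squarate (3,4-dimethoxycyclobut-3-ene-1,2-dione) | COC1=C(OC)C(=O)C1=O | starting material
2 | 4-hydroxy-2,3-dimethoxycyclobut-2-en-1-one (racemic) | COC1=C(OC)C(O)C1=O | intermediate
3 | 4-[(tert-butyldimethylsilyl)oxy]-2,3-dimethoxycyclobut-2-en-1-one (racemic) | COC1=C(OC)C(O[Si](C)(C)C(C)(C)C)C1=O | intermediate
4 | 3-bromo-1-(triisopropylsilyl)-1H-indole | Brc1cn([Si](C(C)C)(C(C)C)C(C)C)c2ccccc12 | starting material
5 | 3-lithio-1-(triisopropylsilyl)-1H-indole (formed in the flask) | [Li]c1cn([Si](C(C)C)(C(C)C)C(C)C)c2ccccc12 | intermediate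
6 | lithium 4-[(tert-butyldimethylsilyl)oxy]-2,3-dimethoxy-1-[1-(triisopropylsilyl)-1H-indol-3-yl]cyclobut-2-en-1-olate (racemic diastereomer mixture, formed in the flask) | COC1=C(OC)C(O[Si](C)(C)C(C)(C)C)C1(O[Li])c2cn([Si](C(C)C)(C(C)C)C(C)C)c3ccccc23 | intermediate
7 | 4-[(tert-butyldimethylsilyl)oxy]-2-methoxy-3-[1-(triisopropylsilyl)-1H-indol-3-yl]cyclobut-2-en-1-one (racemic) | COC1=C(c2cn([Si](C(C)C)(C(C)C)C(C)C)c3ccccc23)C(O[Si](C)(C)C(C)(C)C)C1=O | intermediate
8 | 7-bromo-1H-indole | Brc1cccc2cc[nH]c12 | starting material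
9 | 4,4,5,5-tetramethyl-2-(3-methylbut-2-en-1-yl)-1,3,2-dioxaborolane | CC(C)=CCB1OC(C)(C)C(C)(C)O1 | starting material
10 | 7-(3-methylbut-2-en-1-yl)-1H-indole | CC(C)=CCc1cccc2cc[nH]c12 | intermediate
11 | 3-iodo-7-(3-methylbut-2-en-1-yl)-1H-indole (formed in the flask) | CC(C)=CCc1cccc2c(I)c[nH]c12 | intermediate
12 | 3-iodo-7-(3-methylbut-2-en-1-yl)-1-(4-methylbenzenesulfonyl)-1H-indole | CC(C)=CCc1cccc2c(I)cn(S(=O)(=O)c3ccc(C)cc3)c12 | intermediate
13 | ethynyltrimethylsilane | C#C[Si](C)(C)C | starting material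
14 | 7-(3-methylbut-2-en-1-yl)-1-(4-methylbenzenesulfonyl)-3-[(trimethylsilyl)ethynyl]-1H-indole | CC(C)=CCc1cccc2c(C#C[Si](C)(C)C)cn(S(=O)(=O)c3ccc(C)cc3)c12 | intermediate
15 | 3-ethynyl-7-(3-methylbut-2-en-1-yl)-1-(4-methylbenzenesulfonyl)-1H-indole | CC(C)=CCc1cccc2c(C#C)cn(S(=O)(=O)c3ccc(C)cc3)c12 | intermediate
16 | lithium acetylide of 15 (formed in the flask) | CC(C)=CCc1cccc2c(C#C[Li])cn(S(=O)(=O)c3ccc(C)cc3)c12 | intermediate
17 | lithium 2-[7-(3-methylbut-2-en-1-yl)-1-(4-methylbenzenesulfonyl)-1H-indol-3-yl]ethyn-1-olate (formed in the flask) | CC(C)=CCc1cccc2c(C#CO[Li])cn(S(=O)(=O)c3ccc(C)cc3)c12 | intermediate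
18 | 7-(3-methylbut-2-en-1-yl)-1-(4-methylbenzenesulfonyl)-3-{[(triisopropylsilyl)oxy]ethynyl}-1H-indole | CC(C)=CCc1cccc2c(C#CO[Si](C(C)C)(C(C)C)C(C)C)cn(S(=O)(=O)c3ccc(C)cc3)c12 | intermediate
19 | (E)-4-[(tert-butyldimethylsilyl)oxy]-2-methoxy-3-[1-(triisopropylsilyl)-1H-indol-3-yl]buta-1,3-dien-1-one (formed in the flask) | O=C=C(OC)/C(c1cn([Si](C(C)C)(C(C)C)C(C)C)c2ccccc12)=C/O[Si](C)(C)C(C)(C)C | intermediate
20 | 4-{(E)-2-[(tert-butyldimethylsilyl)oxy]-1-[1-(triisopropylsilyl)-1H-indol-3-yl]ethenyl}-4-methoxy-2-[7-(3-methylbut-2-en-1-yl)-1-(4-methylbenzenesulfonyl)-1H-indol-3-yl]-3-[(triisopropylsilyl)oxy]cyclobut-2-en-1-one (racemic, formed in the flask) | O=C1C(c2cn(S(=O)(=O)c3ccc(C)cc3)c3c(CC=C(C)C)cccc23)=C(O[Si](C(C)C)(C(C)C)C(C)C)C1(OC)/C(c1cn([Si](C(C)C)(C(C)C)C(C)C)c2ccccc12)=C/O[Si](C)(C)C(C)(C)C | intermediate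
21 | (3Z,5E)-6-[(tert-butyldimethylsilyl)oxy]-4-methoxy-2-[7-(3-methylbut-2-en-1-yl)-1-(4-methylbenzenesulfonyl)-1H-indol-3-yl]-3-[(triisopropylsilyl)oxy]-5-[1-(triisopropylsilyl)-1H-indol-3-yl]hexa-1,3,5-trien-1-one (formed in the flask) | O=C=C(c1cn(S(=O)(=O)c2ccc(C)cc2)c2c(CC=C(C)C)cccc12)/C(O[Si](C(C)C)(C(C)C)C(C)C)=C(OC)\C(c1cn([Si](C(C)C)(C(C)C)C(C)C)c2ccccc12)=C\O[Si](C)(C)C(C)(C)C | intermediate
22 | 6-[(tert-butyldimethylsilyl)oxy]-4-methoxy-2-[7-(3-methylbut-2-en-1-yl)-1-(4-methylbenzenesulfonyl)-1H-indol-3-yl]-3-[(triisopropylsilyl)oxy]-5-[1-(triisopropylsilyl)-1H-indol-3-yl]cyclohexa-2,4-dien-1-one (racemic, formed in the flask) | O=C1C(c2cn(S(=O)(=O)c3ccc(C)cc3)c3c(CC=C(C)C)cccc23)=C(O[Si](C(C)C)(C(C)C)C(C)C)C(OC)=C(c2cn([Si](C(C)C)(C(C)C)C(C)C)c3ccccc23)C1O[Si](C)(C)C(C)(C)C | intermediate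
23 | 2-[(tert-butyldimethylsilyl)oxy]-4-methoxy-6-[7-(3-methylbut-2-en-1-yl)-1-(4-methylbenzenesulfonyl)-1H-indol-3-yl]-5-[(triisopropylsilyl)oxy]-3-[1-(triisopropylsilyl)-1H-indol-3-yl]phenol | Oc1c(-c2cn(S(=O)(=O)c3ccc(C)cc3)c3c(CC=C(C)C)cccc23)c(O[Si](C(C)C)(C(C)C)C(C)C)c(OC)c(-c2cn([Si](C(C)C)(C(C)C)C(C)C)c3ccccc23)c1O[Si](C)(C)C(C)(C)C | intermediate
24 | 6-(1H-indol-3-yl)-5-methoxy-3-[7-(3-methylbut-2-en-1-yl)-1-(4-methylbenzenesulfonyl)-1H-indol-3-yl]benzene-1,2,4-triol (formed in the flask) | COc1c(-c2c[nH]c3ccccc23)c(O)c(O)c(-c2cn(S(=O)(=O)c3ccc(C)cc3)c3c(CC=C(C)C)cccc23)c1O | intermediate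
25 | 5-hydroxy-3-(1H-indol-3-yl)-2-methoxy-6-[7-(3-methylbut-2-en-1-yl)-1-(4-methylbenzenesulfonyl)-1H-indol-3-yl]cyclohexa-2,5-diene-1,4-dione | COC1=C(c2c[nH]c3ccccc23)C(=O)C(O)=C(c2cn(S(=O)(=O)c3ccc(C)cc3)c3c(CC=C(C)C)cccc23)C1=O | intermediate
26 | 5-hydroxy-3-(1H-indol-3-yl)-2-methoxy-6-[7-(3-methylbut-2-en-1-yl)-1H-indol-3-yl]cyclohexa-2,5-diene-1,4-dione | COC1=C(c2c[nH]c3ccccc23)C(=O)C(O)=C(c2c[nH]c3c(CC=C(C)C)cccc23)C1=O | intermediate
27 | 3-(1H-indol-3-yl)-2,5-dimethoxy-6-[7-(3-methylbut-2-en-1-yl)-1H-indol-3-yl]cyclohexa-2,5-diene-1,4-dione (CNP0256613.0) | COC1=C(c2c[nH]c3ccccc23)C(=O)C(OC)=C(c2c[nH]c3c(CC=C(C)C)cccc23)C1=O | target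

**Step count and risks**

Total step count: 12 (steps 1–3 for the cyclobutenone, steps 4–8 for the siloxyalkyne, steps 9–12 after convergence).
Longest linear sequence: 9 steps (steps 4–12, from 7-bromoindole 8).

Steps most likely to fail:

1. Step 9. The intermolecular [2+2] joins two fully substituted, hindered partners and may be slow, so that oligomerisation of ketene 19, or acylation of the product phenol by 19, could compete with productive cycloaddition. The fallback sets out from 10 and comes back to the route at 27; it builds the quinone ring from a preformed quinone by stepwise acid-promoted conjugate addition of the indoles. Commercial 2,5-dichloro-1,4-benzoquinone and commercial indole would be combined under HCl in THF and the adduct re-oxidised with DDQ to 2,5-dichloro-3-(1H-indol-3-yl)cyclohexa-2,5-diene-1,4-dione F1. Compound 10 would then be added to the only free ring position of F1 in acetic acid (the milder acid spares the prenyl group) and re-oxidation with DDQ should give 2,5-dichloro-3-(1H-indol-3-yl)-6-[7-(3-methylbut-2-en-1-yl)-1H-indol-3-yl]cyclohexa-2,5-diene-1,4-dione F2. NaOH in aqueous MeOH would exchange both vinylogous acid chlorides to give 2,5-dihydroxy-3-(1H-indol-3-yl)-6-[7-(3-methylbut-2-en-1-yl)-1H-indol-3-yl]cyclohexa-2,5-diene-1,4-dione F3, and double O-methylation (Me2SO4, K2CO3, acetone) should give 27.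

2. Step 8. Oxygen transfer to the acetylide may be incomplete, the peroxide or amide base may attack the N-sulfonyl group, and the ynolate may be silylated on carbon or protonated, giving ketene-derived products instead of the siloxyalkyne. The fallback sets out from 12 and comes back to the route at 18; it generates the same ynolate by one-carbon insertion into an ester instead of by acetylide oxidation. Carbonylation of 12 (Pd(OAc)2, 1,1'-bis(diphenylphosphino)ferrocene, CO, MeOH, Et3N, DMF) would give methyl 7-(3-methylbut-2-en-1-yl)-1-(4-methylbenzenesulfonyl)-1H-indole-3-carboxylate F4. A Kowalski ester homologation (LiCHBr2 from CH2Br2 and lithium 2,2,6,6-tetramethylpiperidide, then LiN(SiMe3)2 and n-BuLi, −78 °C → rt) should carry F4 through the bromo-enolate carbenoid rearrangement to ynolate 17, which would be silylated on oxygen with TIPSCl to give 18.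

3. Step 3. The weakly electrophilic vinylogous-ester carbonyl of 3 may add the aryllithium sluggishly, and the trifluoroacetylation-induced ionisation may be accompanied by loss of the silyl groups or by ionisation at the wrong terminus. The fallback sets out from 1 and 4 and comes back to the route at 7; it installs the indole on the squarate itself and postpones the reduction. Addition of 5 (from 4, t-BuLi) to 1 at −78 °C with an NH4Cl quench would give 4-hydroxy-2,3-dimethoxy-4-[1-(triisopropylsilyl)-1H-indol-3-yl]cyclobut-2-en-1-one F5. 1,2-Reduction of its carbonyl (i-Bu2AlH, THF, −78 °C) would give 3,4-dimethoxy-1-[1-(triisopropylsilyl)-1H-indol-3-yl]cyclobut-3-ene-1,2-diol F6. Brief exposure to pyridinium p-toluenesulfonate in wet CH2Cl2 should ionise the tertiary, indole-stabilised hydroxyl and transpose the carbonyl to give 4-hydroxy-2-methoxy-3-[1-(triisopropylsilyl)-1H-indol-3-yl]cyclobut-2-en-1-one F7, and silylation (TBSCl, imidazole, DMF) would give 7.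

Further compounds
F1 | step 9 | 2,5-dichloro-3-(1H-indol-3-yl)cyclohexa-2,5-diene-1,4-dione | O=C1C=C(Cl)C(=O)C(c2c[nH]c3ccccc23)=C1Cl
F2 | step 9 | 2,5-dichloro-3-(1H-indol-3-yl)-6-[7-(3-methylbut-2-en-1-yl)-1H-indol-3-yl]cyclohexa-2,5-diene-1,4-dione | O=C1C(c2c[nH]c3c(CC=C(C)C)cccc23)=C(Cl)C(=O)C(c2c[nH]c3ccccc23)=C1Cl
F3 | step 9 | 2,5-dihydroxy-3-(1H-indol-3-yl)-6-[7-(3-methylbut-2-en-1-yl)-1H-indol-3-yl]cyclohexa-2,5-diene-1,4-dione | O=C1C(c2c[nH]c3c(CC=C(C)C)cccc23)=C(O)C(=O)C(c2c[nH]c3ccccc23)=C1O
F4 | step 8 | methyl 7-(3-methylbut-2-en-1-yl)-1-(4-methylbenzenesulfonyl)-1H-indole-3-carboxylate | COC(=O)c1cn(S(=O)(=O)c2ccc(C)cc2)c2c(CC=C(C)C)cccc12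
F5 | step 3 | 4-hydroxy-2,3-dimethoxy-4-[1-(triisopropylsilyl)-1H-indol-3-yl]cyclobut-2-en-1-one (racemic) | COC1=C(OC)C(O)(c2cn([Si](C(C)C)(C(C)C)C(C)C)c3ccccc23)C1=O
F6 | step 3 | 3,4-dimethoxy-1-[1-(triisopropylsilyl)-1H-indol-3-yl]cyclobut-3-ene-1,2-diol (racemic diastereomer mixture) | COC1=C(OC)C(O)(c2cn([Si](C(C)C)(C(C)C)C(C)C)c3ccccc23)C1O
F7 | step 3 | 4-hydroxy-2-methoxy-3-[1-(triisopropylsilyl)-1H-indol-3-yl]cyclobut-2-en-1-one (racemic) | COC1=C(c2cn([Si](C(C)C)(C(C)C)C(C)C)c3ccccc23)C(O)C1=O
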